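**Assumptions:** The stereocentre in the SMILES is (S) (CIP order OH > C(=O)Ar > CH2Ar > H), and that enantiomer is the target. Catalysts, bases and solvents are not numbered. An2CH = bis(4-methoxyphenyl)methyl.

## Retrosynthetic overview
1. No ring is built. Both benzene rings are purchased (4-bromoresorcinol and 4-hydroxybenzaldehyde), and the last step is one mild acidic global deprotection.
2. Both prenyl groups come from a single double aromatic Claisen rearrangement of a bis(1,1-dimethylallyl) aryl ether. Until then, these ethers also serve as the A-ring phenol protecting groups.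
3. The key disconnection is Cα–Cβ, which avoids both the chalcone aldol/epoxide route and the aryl-metal plus chiral lactate route. A catalytic asymmetric phase-transfer benzylation of an achiral aryl glycolyl ketone forms the skeleton and the (S) centre in one step, under base-only conditions that leave the olefins alone.
4. The aryl glycolyl ketone comes from an aryllithium and a glycolate Weinreb amide. The bis-ether comes from Pd-catalysed O-tert-prenylation of 4-bromoresorcinol.

## Route

**Step 1**
Reactants: 1, 2-methylbut-3-en-2-ol
Product: 2, tert-butyl (2-methylbut-3-en-2-yl) carbonate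
Conditions: n-BuLi, THF, −78 → 0 °C; Boc2O, → rt
Reagents that add atoms: di-tert-butyl dicarbonate, CC(C)(C)OC(=O)OC(=O)OC(C)(C)C
Why: O-acylation of the lithium tertiary alkoxide (carbonate formation) gives the ionisable allyl carbonate needed for the Tsuji–Trost step.

**Step 2**
Reactants: 3, 4-bromoresorcinol; 2 (3 equiv)
Product: 4, 1-bromo-2,4-bis[(2-methylbut-3-en-2-yl)oxy]benzene
Conditions: Pd(PPh3)4 (5 mol %), THF, 0–5 °C, stop at full conversion
Reagents that add atoms: none beyond numbered reactant 2 (it delivers two C5H9 units; CO2 and t-BuOH are lost)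
Why: In this Tsuji–Trost O-allylation, Pd(0) ionises 2, the released tert-butoxide deprotonates the phenol, and the phenoxide attacks the more substituted π-allyl terminus under kinetic control, at a temperature where the electron-rich Ar–Br bond does not add to Pd(0).

**Step 3**
Reactants: 5, bis(4-methoxyphenyl)methanol; 6, 2-chloro-N-methoxy-N-methylacetamide
Product: 7, 2-[bis(4-methoxyphenyl)methoxy]-N-methoxy-N-methylacetamide
Conditions: NaH, n-Bu4NI (cat.), THF, 0 °C → rt
Reagents that add atoms: none beyond the numbered reactants
Why: This is a Williamson ether synthesis, in which SN2 displacement at the activated α-chloro amide is much faster than attack at the Weinreb carbonyl.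

**Step 4**
Reactants: 4; 7
Product: 8, 2-[bis(4-methoxyphenyl)methoxy]-1-{2,4-bis[(2-methylbut-3-en-2-yl)oxy]phenyl}ethan-1-one
Conditions: n-BuLi, THF, −78 °C, 20 min; add 7, −78 → −30 °C; sat. aq NH4Cl
Reagents that add atoms: none beyond the numbered reactants
Why: Br/Li exchange followed by Weinreb ketone synthesis works because the chelated tetrahedral intermediate prevents over-addition, and at −78 °C the o-(allyloxy)aryllithium does not undergo 5-exo carbolithiation.

**Step 5**
Reactants: 9, 4-hydroxybenzaldehyde
Product: 10, 4-(methoxymethoxy)benzaldehyde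
Conditions: MOMCl, i-Pr2NEt, CH2Cl2, 0 °C → rt
Reagents that add atoms: chloromethyl methyl ether, COCCl
Why: This is standard phenol O-alkylation (MOM acetal formation).

**Step 6**
Reactants: 10
Product: 11, [4-(methoxymethoxy)phenyl]methanol
Conditions: NaBH4, MeOH, 0 °C
Reagents that add atoms: none
Why: Borohydride reduces the aldehyde and the MOM group is inert to it.

**Step 7**
Reactants: 11
Product: 12, 1-(bromomethyl)-4-(methoxymethoxy)benzene (used fresh)
Conditions: CBr4, PPh3, 2,6-lutidine, CH2Cl2, 0 °C
Reagents that add atoms: carbon tetrabromide, BrC(Br)(Br)Br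
Why: The Appel bromination is essentially neutral, so the acid-labile MOM acetal survives.

**Step 8 (key step)**
Reactants: 8; 12 (3 equiv)
Product: 13, (2S)-2-[bis(4-methoxyphenyl)methoxy]-1-{2,4-bis[(2-methylbut-3-en-2-yl)oxy]phenyl}-3-[4-(methoxymethoxy)phenyl]propan-1-one
Conditions: O-allyl-N-(2,3,4-trifluorobenzyl)cinchonidinium bromide (10 mol %, two operations from cinchonidine), CsOH·H2O (4 equiv), CH2Cl2/hexane 1:1, −35 °C, 24 h. Expected about 85–90 % ee, raised to ≥99 % by crystallisation of 13 or 14, or by preparative chiral HPLC.
Reagents that add atoms: none beyond the numbered reactants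
Why: In this cinchona-ammonium asymmetric phase-transfer alkylation of a glycolate-type aryl ketone, the interfacial Z-enolate is held as a tight ion pair against the cinchonidinium cation through π-contacts with the diarylmethyl ether and the aryl ketone, so the benzyl bromide reaches only the Si face of Cα and gives the (S) sense known for this catalyst family with benzhydryl-protected alkoxyacetophenones and benzylic bromides.

**Step 9**
Reactants: 13
Product: 14, (2S)-2-[bis(4-methoxyphenyl)methoxy]-1-[2,4-dihydroxy-3,5-bis(3-methylbut-2-en-1-yl)phenyl]-3-[4-(methoxymethoxy)phenyl]propan-1-one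
Conditions: degassed DMF, BHT (trace), 120 °C, 2–4 h
Reagents that add atoms: none
Why: In this double aromatic Claisen ([3,3]) rearrangement with allyl inversion, the 2-O unit can only go to C3 because C1 is blocked, and the 4-O unit of a non-chelated 2-alkoxy aryl ketone prefers the unhindered C5 (its only option if C3 fills first), so both orders give the 3,5-diprenyl pattern while the neutral medium leaves the α-alkoxy stereocentre untouched.

**Step 10**
Reactants: 14
Product: 15, Lespeflorin C6, (2S)-1-[2,4-dihydroxy-3,5-bis(3-methylbut-2-en-1-yl)phenyl]-2-hydroxy-3-(4-hydroxyphenyl)propan-1-one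
Conditions: 3 M aq HCl/MeOH (1:6), 1,3,5-trimethoxybenzene (5 equiv, cation scavenger), 40 °C, 1–2 h, Ar
Reagents that add atoms: none
Why: Acid solvolysis removes the MOM acetal and the trityl-like An2CH ether (SN1 at the diarylmethyl carbon), so the Cα–O bond is never broken and (S) is retained, and dilute HCl/MeOH is the usual MOM-removal medium for prenylated polyphenols.

## Compound list
1 | 2-methylbut-3-en-2-ol | C=CC(C)(C)O | starting material
2 | tert-butyl (2-methylbut-3-en-2-yl) carbonate | C=CC(C)(C)OC(=O)OC(C)(C)C | intermediate
3 | 4-bromoresorcinol | Oc1ccc(Br)c(O)c1 | starting material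
4 | 1-bromo-2,4-bis[(2-methylbut-3-en-2-yl)oxy]benzene | C=CC(C)(C)Oc1ccc(Br)c(OC(C)(C)C=C)c1 | intermediate
5 | bis(4-methoxyphenyl)methanol | COc1ccc(cc1)C(O)c1ccc(OC)cc1 | starting material
6 | 2-chloro-N-methoxy-N-methylacetamide | ClCC(=O)N(C)OC | starting material
7 | 2-[bis(4-methoxyphenyl)methoxy]-N-methoxy-N-methylacetamide | COc1ccc(cc1)C(OCC(=O)N(C)OC)c1ccc(OC)cc1 | intermediate
8 | 2-[bis(4-methoxyphenyl)methoxy]-1-{2,4-bis[(2-methylbut-3-en-2-yl)oxy]phenyl}ethan-1-one | C=CC(C)(C)Oc1ccc(C(=O)COC(c2ccc(OC)cc2)c2ccc(OC)cc2)c(OC(C)(C)C=C)c1 | intermediate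
9 | 4-hydroxybenzaldehyde | O=Cc1ccc(O)cc1 | starting material
10 | 4-(methoxymethoxy)benzaldehyde | COCOc1ccc(C=O)cc1 | intermediate
11 | [4-(methoxymethoxy)phenyl]methanol | COCOc1ccc(CO)cc1 | intermediate
12 | 1-(bromomethyl)-4-(methoxymethoxy)benzene | COCOc1ccc(CBr)cc1 | intermediate
13 | (2S)-benzylated bis(tert-prenyl ether) ketone (full name in Step 8) | C=CC(C)(C)Oc1ccc(C(=O)[C@@H](OC(c2ccc(OC)cc2)c2ccc(OC)cc2)Cc2ccc(OCOC)cc2)c(OC(C)(C)C=C)c1 | intermediate
14 | (2S)-3,5-diprenyl-2,4-dihydroxyphenyl ketone, α-O-An2CH, 4′-O-MOM (full name in Step 9) | CC(C)=CCc1cc(C(=O)[C@@H](OC(c2ccc(OC)cc2)c2ccc(OC)cc2)Cc2ccc(OCOC)cc2)c(O)c(CC=C(C)C)c1O | intermediate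
15 | Lespeflorin C6, (2S) | CC(C)=CCc1cc(C(=O)[C@@H](O)Cc2ccc(O)cc2)c(O)c(CC=C(C)C)c1O | target

## Totals
- **Total steps:** 10.
- **Longest linear sequence:** 6, either 1→2→4→8→13→14→15 or 9→10→11→12→13→14→15. It is 5 steps from 4-bromoresorcinol.

## Three steps most likely to fail
1. **Step 8.**
   - Risk: The bulky ortho tert-alkoxy group, the more electron-rich and therefore less acidic ketone, and the anisyl variant of the benzhydryl ether could each lower rate or ee.
   - Fallback: Abandon the Cα–Cβ alkylation and take the stereocentre from the chiral pool. L-tyrosine is converted to (S)-4-hydroxyphenyllactic acid by retentive diazotisation, then O-protected and converted to the Weinreb amide. The aryllithium from 4 is added to that amide to reach 13 directly.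
2. **Step 9.**
   - Risk: Isoprene loss, or 4-O→C3 migration followed by Claisen–Cope transfer of the 2-O unit, which would put a reverse-prenyl group at C5.
   - Fallback: Install the prenyl groups by C–C coupling instead of sigmatropy. Resorcinol bis-MOM ether undergoes two successive directed ortho-lithiation/Cu-mediated prenylations with prenyl bromide (C2, then C4). A third lithiation at C6 and acylation with 7 gives the ketone, and the phase-transfer benzylation is then run on the already prenylated substrate.
3. **Step 10.**
   - Risk: Acid-induced chroman formation from the o-prenylphenols, Friedel–Crafts capture of the An2CH cation, or partial racemisation.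
   - Fallback: Switch to a non-acidic protecting-group scheme. Use 4-(TIPSO)benzyl bromide in Step 8 and remove An2CH oxidatively with DDQ at the stage of 13, before any prenylphenol exists. Run the Claisen rearrangement on the free α-hydroxy ketone and finish with TBAF/AcOH.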